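**Atom labels** (germacrane skeleton of the target): C1 furanone C=O, C2 furanone CH, C3 furanone C–O carbon, C4(=C15H2), C5 (CHOH), C6 (CH–O-methacrylate), C7, C8 (lactone CH–O), C9 (CH2), C10 (quaternary, methyl C14), C11(=C13H2), C12 (lactone C=O).

**Retrosynthetic overview**
1. Target ⇐ C5 silyl ether; the ten-membered carbocycle and the cis-γ-lactone close together by intramolecular Barbier allylation (C7–C8) of a (Z)-2-(bromomethyl)enoate onto the C8 aldehyde.
2. Furanone (first ring) ⇐ carbonylative Sonogashira union of a C4 vinyl bromide (east) with a tertiary propargylic alcohol (west), C3 coming from CO, then gold-catalysed cycloisomerisation.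
3. East piece ⇐ vinylalumination of an α-acyloxy aldehyde; the C6–O ester comes from an enamine-catalysed α-methacryloyloxylation; C5 comes from a phosphoric-acid-catalysed allylboration of 2-bromoacrolein.
4. West piece ⇐ chiral-diol-catalysed allylboration of a silyl ynone (C10), then ozonolysis/acetalisation.
5. Ring order: furanone (step 9), then carbocycle and lactone in one step (step 12).

**Assumption:** 2-allyl-1,3,2-dioxaborinane and 2-bromoacrolein are taken as catalogue reagents, and the (S)-diol catalyst of step 1 is taken to give the (R)-carbinol; if the sense proves opposite, the (R)-catalyst is used and nothing else changes.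

Step 1
Reactants: 1 4-(trimethylsilyl)but-3-yn-2-one; 2 2-allyl-1,3,2-dioxaborinane
Product: 3 (R)-3-methyl-1-(trimethylsilyl)hex-5-en-1-yn-3-ol
Conditions: (S)-3,3′-dibromo-1,1′-bi-2-naphthol (5 mol %), t-BuOH (2 equiv), toluene, rt; aq. NaHCO3 work-up
Reagents that add atoms: none
Why: Chiral-diol-catalysed asymmetric allylboration of a ketone: the binaphthol exchanges onto boron and the allyl group is delivered through a closed chair transition state to one face of the alkynyl methyl ketone, which sets C10 (R).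

Step 2
Reactants: 3 (R)-3-methyl-1-(trimethylsilyl)hex-5-en-1-yn-3-ol
Product: 6 (R)-5,5-dimethoxy-3-methylpent-1-yn-3-ol, via aldehyde 4 (not isolated), via silyl acetal 5 (not isolated)
Conditions: O3, CH2Cl2/MeOH, −78 °C; Me2S; then HC(OMe)3, PPTS, rt; then K2CO3, MeOH, rt
Reagents that add atoms: ozone, [O-][O+]=O (its oxygen is carried by 4 only); trimethyl orthoformate, COC(OC)OC
Why: Chemoselective ozonolysis of the terminal alkene (the silylalkyne reacts far more slowly), in-pot acetalisation of the retro-aldol-prone β-hydroxy aldehyde and base-mediated C-desilylation; C10 is not touched.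

Step 3
Reactants: 7 2-bromoprop-2-enal (2-bromoacrolein); 8 allylboronic acid pinacol ester
Product: 9 (R)-2-bromohexa-1,5-dien-3-ol
Conditions: (R)-TRIP [(R)-3,3′-bis(2,4,6-triisopropylphenyl)-1,1′-binaphthyl-2,2′-diyl hydrogen phosphate] (5 mol %), 4 Å MS, toluene, −30 °C; aq. work-up
Reagents that add atoms: none
Why: Chiral phosphoric acid-catalysed allylboration of an aldehyde through a closed chair transition state; the acid binds the boronate oxygen and the formyl hydrogen and directs attack to the Re face, which sets C5 (R here, S in the target).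

Step 4
Reactants: 9 (R)-2-bromohexa-1,5-dien-3-ol
Product: 10 (R)-[(2-bromohexa-1,5-dien-3-yl)oxy](tert-butyl)dimethylsilane
Conditions: t-BuMe2SiOSO2CF3, 2,6-lutidine, CH2Cl2, −78 to 0 °C
Reagents that add atoms: tert-butyldimethylsilyl triflate, CC(C)(C)[Si](C)(C)OS(=O)(=O)C(F)(F)F
Why: Standard O-silylation of a secondary allylic alcohol; the stereocentre is not involved.

Step 5
Reactants: 10 (R)-[(2-bromohexa-1,5-dien-3-yl)oxy](tert-butyl)dimethylsilane
Product: 11 (R)-4-bromo-3-[(tert-butyldimethylsilyl)oxy]pent-4-enal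
Conditions: O3 (1.0 equiv), CH2Cl2, −78 °C; PPh3
Reagents that add atoms: ozone, [O-][O+]=O
Why: Ozonolysis with reductive work-up; the electron-poor bromoalkene reacts far more slowly than the monosubstituted alkene, and C5 is untouched.

Step 6
Reactants: 12 2-methylprop-2-enoyl chloride (methacryloyl chloride), 2 equiv in total
Product: 13 bis(2-methylprop-2-enoyl) peroxide
Conditions: 12 (2.0 equiv), 30 % aq. H2O2 (1.0 equiv), aq. NaOH (2.0 equiv), Et2O, −5 °C, BHT (1 mol %); kept as a titrated, cold Et2O solution and never concentrated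
Reagents that add atoms: hydrogen peroxide, OO; second equivalent of 2-methylprop-2-enoyl chloride 12, CC(=C)C(=O)Cl
Why: Two-fold Schotten–Baumann acylation of hydrogen peroxide, in which each O–H is acylated by one equivalent of the acid chloride under biphasic base; this is the standard route to symmetrical diacyl peroxides.

Step 7
Reactants: 11 (R)-4-bromo-3-[(tert-butyldimethylsilyl)oxy]pent-4-enal; 13 bis(2-methylprop-2-enoyl) peroxide
Product: 14 (2S,3R)-4-bromo-3-[(tert-butyldimethylsilyl)oxy]-1-oxopent-4-en-2-yl 2-methylprop-2-enoate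
Conditions: (S)-2-(triphenylmethyl)pyrrolidine (10 mol %), hydroquinone (10 mol %), THF, 0 °C; used at once
Reagents that add atoms: none
Why: Proposed new method: enamine-catalysed asymmetric α-methacryloyloxylation, in which the (E)-enamine of 11 attacks the O–O bond of the unsaturated diacyl peroxide (SN2 at oxygen) from the face left open by the trityl group, so that C6–O and the ester are installed together with the (2S) configuration (anti to the C5 silyloxy group), while hydroquinone suppresses radical chain decomposition and the α-methyl group keeps the acrylate a poor Michael acceptor for the enamine; the closest known reaction is the amine-catalysed α-benzoyloxylation of aldehydes with dibenzoyl peroxide.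

Step 8
Reactants: 14 (2S,3R)-4-bromo-3-[(tert-butyldimethylsilyl)oxy]-1-oxopent-4-en-2-yl 2-methylprop-2-enoate; 15 methyl propiolate
Product: 18 methyl (3RS,4R,5R)-6-bromo-5-[(tert-butyldimethylsilyl)oxy]-4-(methacryloyloxy)-2-methylidene-3-[(triethylsilyl)oxy]hept-6-enoate, via vinylalane 16 (not isolated), via aluminium alkoxide 17 (not isolated)
Conditions: i-Bu2AlH, N-methylmorpholine N-oxide, THF, 0 °C, then 15; then 14, 0 °C; then Et3SiOSO2CF3, 2,6-lutidine, −20 °C
Reagents that add atoms: diisobutylaluminium hydride, CC(C)C[AlH]CC(C)C (its aluminium and isobutyl groups are carried by 16 and 17 only); triethylsilyl triflate, CC[Si](CC)(CC)OS(=O)(=O)C(F)(F)F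
Why: Vinylalumination (a Morita–Baylis–Hillman surrogate): hydroalumination of the propiolate gives the α-aluminoacrylate, which adds 1,2 to the aldehyde, and the aluminium alkoxide is silylated in the pot; the new C7 carbinol centre is uncontrolled and is erased in step 11.

Step 9
Reactants: 18 silyl-protected bromo ester from step 8; 6 (R)-5,5-dimethoxy-3-methylpent-1-yn-3-ol
Product: 20 methyl (3RS,4S,5S)-5-[(tert-butyldimethylsilyl)oxy]-6-[(5R)-5-(2,2-dimethoxyethyl)-5-methyl-4-oxo-4,5-dihydrofuran-2-yl]-4-(methacryloyloxy)-2-methylidene-3-[(triethylsilyl)oxy]hept-6-enoate, via ynone 19 (not isolated)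
Conditions: Pd(OAc)2 (5 mol %), Xantphos (6 mol %), CuI (5 mol %), Et3N (3 equiv), CO (5 bar), toluene, 60 °C; silica plug; then AuCl[P(C6H4-4-CF3)3] (5 mol %), AgOSO2CF3 (5 mol %), toluene, rt
Reagents that add atoms: carbon monoxide, [C-]#[O+]
Why: Carbonylative Sonogashira coupling joins C4 to C2 through the CO carbon (C3), and gold-catalysed cycloisomerisation of the resulting γ-hydroxy ynone gives the 3(2H)-furanone; the C10–O bond is never broken and no stereocentre is touched.

Step 10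
Reactants: 20 furanone from step 9
Product: 21 methyl (3RS,4R,5S)-5-[(tert-butyldimethylsilyl)oxy]-3-hydroxy-4-(methacryloyloxy)-2-methylidene-6-[(5R)-5-methyl-4-oxo-5-(2-oxoethyl)-4,5-dihydrofuran-2-yl]hept-6-enoate
Conditions: TsOH·H2O (0.2 equiv), acetone/H2O (10:1), rt
Reagents that add atoms: water, O
Why: Mild acid hydrolysis removes the triethylsilyl ether and the dimethyl acetal while the hindered tert-butyldimethylsilyl ether survives; no base is present that could trigger β-elimination of the furanone oxygen from the new aldehyde.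

Step 11
Reactants: 21 hydroxy aldehyde from step 10
Product: 22 methyl (2Z,4R,5S)-2-(bromomethyl)-5-[(tert-butyldimethylsilyl)oxy]-4-(methacryloyloxy)-6-[(5R)-5-methyl-4-oxo-5-(2-oxoethyl)-4,5-dihydrofuran-2-yl]hepta-2,6-dienoate
Conditions: PBr3 (0.4 equiv), Et2O, −20 to 0 °C
Reagents that add atoms: phosphorus tribromide, BrP(Br)Br
Why: SN2′ bromination with allylic transposition of a Morita–Baylis–Hillman alcohol, which gives the (Z)-2-(bromomethyl)enoate and removes the C7 carbinol centre.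

Step 12
Reactants: 22 bromo aldehyde from step 11
Product: 24 (5S,6R,7S,8S,10R)-5-[(tert-butyldimethylsilyl)oxy]-1-oxo-3,10-epoxygermacra-2,4(15),11(13)-trien-8,12-olid-6-yl 2-methylprop-2-enoate, via hydroxy ester 23 (not isolated)
Conditions: Zn, sat. aq. NH4Cl/THF (1:4), 0.005 M, rt; then PPTS, CH2Cl2, rt
Reagents that add atoms: none
Why: Intramolecular Barbier allylation: the allylzinc from the (Z)-bromide adds at C7 through a cyclic chair transition state (C6 axial, C9 equatorial), giving the syn C7/C8 pair that lactonises to the cis-γ-lactone, and the C6 stereocentre (C6–H eclipsing the enoate plane, ring tether on the attacked face) directs the aldehyde to the face that gives 7S,8S.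

Step 13
Reactants: 24 silyl-protected macrolide from step 12
Product: 25 (5S,6R,7S,8S,10R)-5-hydroxy-1-oxo-3,10-epoxygermacra-2,4(15),11(13)-trien-8,12-olid-6-yl 2-methylprop-2-enoate (CNP0142847.2)
Conditions: HF·pyridine, pyridine/THF, 0 °C to rt
Reagents that add atoms: none
Why: Fluoride desilylation under buffered acidic conditions, which avoids base-induced migration of the methacrylate to the freed C5 hydroxyl and leaves the α-methylene lactone alone.

**Compound list**
1 | 4-(trimethylsilyl)but-3-yn-2-one | CC(=O)C#C[Si](C)(C)C | starting material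
2 | 2-allyl-1,3,2-dioxaborinane | C=CCB1OCCCO1 | starting material
3 | (R)-3-methyl-1-(trimethylsilyl)hex-5-en-1-yn-3-ol | C[Si](C)(C)C#C[C@](C)(O)CC=C | intermediate
4 | (R)-3-hydroxy-3-methyl-5-(trimethylsilyl)pent-4-ynal | C[Si](C)(C)C#C[C@](C)(O)CC=O | intermediate
5 | (R)-5,5-dimethoxy-3-methyl-1-(trimethylsilyl)pent-1-yn-3-ol | C[Si](C)(C)C#C[C@](C)(O)CC(OC)OC | intermediate
6 | (R)-5,5-dimethoxy-3-methylpent-1-yn-3-ol | C#C[C@](C)(O)CC(OC)OC | intermediate
7 | 2-bromoprop-2-enal | C=C(Br)C=O | starting material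
8 | allylboronic acid pinacol ester | C=CCB1OC(C)(C)C(C)(C)O1 | starting material
9 | (R)-2-bromohexa-1,5-dien-3-ol | C=C(Br)[C@H](O)CC=C | intermediate
10 | (R)-[(2-bromohexa-1,5-dien-3-yl)oxy](tert-butyl)dimethylsilane | C=C(Br)[C@H](O[Si](C)(C)C(C)(C)C)CC=C | intermediate
11 | (R)-4-bromo-3-[(tert-butyldimethylsilyl)oxy]pent-4-enal | C=C(Br)[C@H](O[Si](C)(C)C(C)(C)C)CC=O | intermediate
12 | 2-methylprop-2-enoyl chloride | CC(=C)C(=O)Cl | starting material
13 | bis(2-methylprop-2-enoyl) peroxide | CC(=C)C(=O)OOC(=O)C(C)=C | intermediate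
14 | (2S,3R)-4-bromo-3-[(tert-butyldimethylsilyl)oxy]-1-oxopent-4-en-2-yl 2-methylprop-2-enoate | C=C(Br)[C@H](O[Si](C)(C)C(C)(C)C)[C@H](OC(=O)C(C)=C)C=O | intermediate
15 | methyl propiolate | C#CC(=O)OC | starting material
16 | methyl 2-(diisobutylalumanyl)prop-2-enoate | C=C([Al](CC(C)C)CC(C)C)C(=O)OC | intermediate
17 | methyl (3RS,4R,5R)-6-bromo-5-[(tert-butyldimethylsilyl)oxy]-3-[(diisobutylalumanyl)oxy]-4-(methacryloyloxy)-2-methylidenehept-6-enoate | C=C(Br)[C@H](O[Si](C)(C)C(C)(C)C)[C@H](OC(=O)C(C)=C)C(O[Al](CC(C)C)CC(C)C)C(=C)C(=O)OC | intermediate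
18 | methyl (3RS,4R,5R)-6-bromo-5-[(tert-butyldimethylsilyl)oxy]-4-(methacryloyloxy)-2-methylidene-3-[(triethylsilyl)oxy]hept-6-enoate | C=C(Br)[C@H](O[Si](C)(C)C(C)(C)C)[C@H](OC(=O)C(C)=C)C(O[Si](CC)(CC)CC)C(=C)C(=O)OC | intermediate
19 | methyl (3RS,4S,5S,10R)-5-[(tert-butyldimethylsilyl)oxy]-10-hydroxy-12,12-dimethoxy-4-(methacryloyloxy)-10-methyl-2,6-dimethylidene-7-oxo-3-[(triethylsilyl)oxy]dodec-8-ynoate | C=C(C(=O)C#C[C@](C)(O)CC(OC)OC)[C@H](O[Si](C)(C)C(C)(C)C)[C@H](OC(=O)C(C)=C)C(O[Si](CC)(CC)CC)C(=C)C(=O)OC | intermediate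
20 | methyl (3RS,4S,5S)-5-[(tert-butyldimethylsilyl)oxy]-6-[(5R)-5-(2,2-dimethoxyethyl)-5-methyl-4-oxo-4,5-dihydrofuran-2-yl]-4-(methacryloyloxy)-2-methylidene-3-[(triethylsilyl)oxy]hept-6-enoate | C=C(C1=CC(=O)[C@@](C)(CC(OC)OC)O1)[C@H](O[Si](C)(C)C(C)(C)C)[C@H](OC(=O)C(C)=C)C(O[Si](CC)(CC)CC)C(=C)C(=O)OC | intermediate
21 | methyl (3RS,4R,5S)-5-[(tert-butyldimethylsilyl)oxy]-3-hydroxy-4-(methacryloyloxy)-2-methylidene-6-[(5R)-5-methyl-4-oxo-5-(2-oxoethyl)-4,5-dihydrofuran-2-yl]hept-6-enoate | C=C(C1=CC(=O)[C@@](C)(CC=O)O1)[C@H](O[Si](C)(C)C(C)(C)C)[C@H](OC(=O)C(C)=C)C(O)C(=C)C(=O)OC | intermediate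
22 | methyl (2Z,4R,5S)-2-(bromomethyl)-5-[(tert-butyldimethylsilyl)oxy]-4-(methacryloyloxy)-6-[(5R)-5-methyl-4-oxo-5-(2-oxoethyl)-4,5-dihydrofuran-2-yl]hepta-2,6-dienoate | C=C(C1=CC(=O)[C@@](C)(CC=O)O1)[C@H](O[Si](C)(C)C(C)(C)C)[C@H](OC(=O)C(C)=C)/C=C(\CBr)C(=O)OC | intermediate
23 | methyl (5S,6R,7S,8S,10R)-5-[(tert-butyldimethylsilyl)oxy]-8-hydroxy-6-(methacryloyloxy)-1-oxo-3,10-epoxygermacra-2,4(15),11(13)-trien-12-oate | C=C(C)C(=O)O[C@@H]1[C@@H](C(=C)C(=O)OC)[C@@H](O)C[C@@]2(C)OC(=CC2=O)C(=C)[C@@H]1O[Si](C)(C)C(C)(C)C | intermediate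
24 | (5S,6R,7S,8S,10R)-5-[(tert-butyldimethylsilyl)oxy]-1-oxo-3,10-epoxygermacra-2,4(15),11(13)-trien-8,12-olid-6-yl 2-methylprop-2-enoate | C=C(C)C(=O)O[C@@H]1[C@H]2C(=C)C(=O)O[C@H]2C[C@@]2(C)OC(=CC2=O)C(=C)[C@@H]1O[Si](C)(C)C(C)(C)C | intermediate
25 | (5S,6R,7S,8S,10R)-5-hydroxy-1-oxo-3,10-epoxygermacra-2,4(15),11(13)-trien-8,12-olid-6-yl 2-methylprop-2-enoate (CNP0142847.2) | C=C(C)C(=O)O[C@@H]1[C@H]2C(=C)C(=O)O[C@H]2C[C@@]2(C)OC(=CC2=O)C(=C)[C@@H]1O | target

**Total step count:** 13. **Longest linear sequence:** 10 (steps 3, 4, 5, 7, 8, 9, 10, 11, 12, 13).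

**Three steps most likely to fail**

Step 7 (the proposed new α-methacryloyloxylation). The peroxide may polymerise or N-acylate the catalyst, the product may lose the β-silyloxy group, and catalyst control may be mismatched with C5. The fallback uses known chemistry, sets out from 11 and returns at 18. (R)-Proline-catalysed α-aminoxylation of 11 with nitrosobenzene (same facial sense) gives (2S,3R)-4-bromo-3-[(tert-butyldimethylsilyl)oxy]-2-[(phenylamino)oxy]pent-4-enal F1. This is taken directly through the vinylalumination and in-pot silylation of step 8 to methyl (3RS,4R,5R)-6-bromo-5-[(tert-butyldimethylsilyl)oxy]-2-methylidene-4-[(phenylamino)oxy]-3-[(triethylsilyl)oxy]hept-6-enoate F2. Cleavage of the N–O bond with Zn in AcOH/THF at 0 °C gives methyl (3RS,4R,5R)-6-bromo-5-[(tert-butyldimethylsilyl)oxy]-4-hydroxy-2-methylidene-3-[(triethylsilyl)oxy]hept-6-enoate F3, and acylation with methacrylic anhydride, DMAP and Et3N gives 18.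

Step 9 (carbonylative coupling and furanone formation). Oxidative addition of the hindered vinyl bromide under CO may be slow and direct, CO-free coupling may compete. The fallback sets out from 6 and 18 and returns at 19. Double deprotonation of 6 (n-BuLi, 2 equiv) and formylation with DMF gives (4R)-4-hydroxy-6,6-dimethoxy-4-methylhex-2-ynal F4. A CrCl2/NiCl2-mediated Nozaki–Hiyama–Kishi coupling of 18 with F4 gives methyl (3RS,4S,5S,7RS,10R)-5-[(tert-butyldimethylsilyl)oxy]-7,10-dihydroxy-12,12-dimethoxy-4-(methacryloyloxy)-10-methyl-2,6-dimethylidene-3-[(triethylsilyl)oxy]dodec-8-ynoate F5. Oxidation of its doubly activated secondary alcohol with MnO2 gives ynone 19, which is cyclised with the gold catalyst as in step 9.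

Step 12 (Barbier macrocyclisation). Substrate control may give the other syn pair (7R,8R), or oligomers. The fallback replaces substrate control by catalyst control; it sets out from 20 and returns at 24. PPTS in MeOH removes only the triethylsilyl group to give methyl (3RS,4R,5S)-5-[(tert-butyldimethylsilyl)oxy]-6-[(5R)-5-(2,2-dimethoxyethyl)-5-methyl-4-oxo-4,5-dihydrofuran-2-yl]-3-hydroxy-4-(methacryloyloxy)-2-methylidenehept-6-enoate F6. Ac2O and DMAP give the corresponding 3-acetate, methyl (3RS,4R,5S)-3-acetoxy-5-[(tert-butyldimethylsilyl)oxy]-6-[(5R)-5-(2,2-dimethoxyethyl)-5-methyl-4-oxo-4,5-dihydrofuran-2-yl]-4-(methacryloyloxy)-2-methylidenehept-6-enoate F7. Pd2(dba)3-catalysed allylic borylation with bis(pinacolato)diboron (toluene, 50 °C) gives methyl (2E,4R,5S)-5-[(tert-butyldimethylsilyl)oxy]-6-[(5R)-5-(2,2-dimethoxyethyl)-5-methyl-4-oxo-4,5-dihydrofuran-2-yl]-4-(methacryloyloxy)-2-[(4,4,5,5-tetramethyl-1,3,2-dioxaborolan-2-yl)methyl]hepta-2,6-dienoate F8. TsOH in wet acetone unmasks the aldehyde to give methyl (2E,4R,5S)-5-[(tert-butyldimethylsilyl)oxy]-4-(methacryloyloxy)-6-[(5R)-5-methyl-4-oxo-5-(2-oxoethyl)-4,5-dihydrofuran-2-yl]-2-[(4,4,5,5-tetramethyl-1,3,2-dioxaborolan-2-yl)methyl]hepta-2,6-dienoate F9. This is cyclised with (R)-TRIP (10 mol %, 4 Å MS, toluene, 0.005 M, rt): Re-face allylboration of the C8 aldehyde through a chair transition state gives 7S,8S, and lactonisation gives 24.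

**Further compounds**
F1 | step 7 | (2S,3R)-4-bromo-3-[(tert-butyldimethylsilyl)oxy]-2-[(phenylamino)oxy]pent-4-enal | C=C(Br)[C@H](O[Si](C)(C)C(C)(C)C)[C@H](ONc1ccccc1)C=O
F2 | step 7 | methyl (3RS,4R,5R)-6-bromo-5-[(tert-butyldimethylsilyl)oxy]-2-methylidene-4-[(phenylamino)oxy]-3-[(triethylsilyl)oxy]hept-6-enoate | C=C(Br)[C@H](O[Si](C)(C)C(C)(C)C)[C@H](ONc1ccccc1)C(O[Si](CC)(CC)CC)C(=C)C(=O)OC
F3 | step 7 | methyl (3RS,4R,5R)-6-bromo-5-[(tert-butyldimethylsilyl)oxy]-4-hydroxy-2-methylidene-3-[(triethylsilyl)oxy]hept-6-enoate | C=C(Br)[C@H](O[Si](C)(C)C(C)(C)C)[C@H](O)C(O[Si](CC)(CC)CC)C(=C)C(=O)OC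
F4 | step 9 | (4R)-4-hydroxy-6,6-dimethoxy-4-methylhex-2-ynal | O=CC#C[C@](C)(O)CC(OC)OC
F5 | step 9 | methyl (3RS,4S,5S,7RS,10R)-5-[(tert-butyldimethylsilyl)oxy]-7,10-dihydroxy-12,12-dimethoxy-4-(methacryloyloxy)-10-methyl-2,6-dimethylidene-3-[(triethylsilyl)oxy]dodec-8-ynoate | C=C(C(O)C#C[C@](C)(O)CC(OC)OC)[C@H](O[Si](C)(C)C(C)(C)C)[C@H](OC(=O)C(C)=C)C(O[Si](CC)(CC)CC)C(=C)C(=O)OC
F6 | step 12 | methyl (3RS,4R,5S)-5-[(tert-butyldimethylsilyl)oxy]-6-[(5R)-5-(2,2-dimethoxyethyl)-5-methyl-4-oxo-4,5-dihydrofuran-2-yl]-3-hydroxy-4-(methacryloyloxy)-2-methylidenehept-6-enoate | C=C(C1=CC(=O)[C@@](C)(CC(OC)OC)O1)[C@H](O[Si](C)(C)C(C)(C)C)[C@H](OC(=O)C(C)=C)C(O)C(=C)C(=O)OC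
F7 | step 12 | methyl (3RS,4R,5S)-3-acetoxy-5-[(tert-butyldimethylsilyl)oxy]-6-[(5R)-5-(2,2-dimethoxyethyl)-5-methyl-4-oxo-4,5-dihydrofuran-2-yl]-4-(methacryloyloxy)-2-methylidenehept-6-enoate | C=C(C1=CC(=O)[C@@](C)(CC(OC)OC)O1)[C@H](O[Si](C)(C)C(C)(C)C)[C@H](OC(=O)C(C)=C)C(OC(C)=O)C(=C)C(=O)OC
F8 | step 12 | methyl (2E,4R,5S)-5-[(tert-butyldimethylsilyl)oxy]-6-[(5R)-5-(2,2-dimethoxyethyl)-5-methyl-4-oxo-4,5-dihydrofuran-2-yl]-4-(methacryloyloxy)-2-[(4,4,5,5-tetramethyl-1,3,2-dioxaborolan-2-yl)methyl]hepta-2,6-dienoate | C=C(C1=CC(=O)[C@@](C)(CC(OC)OC)O1)[C@H](O[Si](C)(C)C(C)(C)C)[C@H](OC(=O)C(C)=C)/C=C(\CB1OC(C)(C)C(C)(C)O1)C(=O)OC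
F9 | step 12 | methyl (2E,4R,5S)-5-[(tert-butyldimethylsilyl)oxy]-4-(methacryloyloxy)-6-[(5R)-5-methyl-4-oxo-5-(2-oxoethyl)-4,5-dihydrofuran-2-yl]-2-[(4,4,5,5-tetramethyl-1,3,2-dioxaborolan-2-yl)methyl]hepta-2,6-dienoate | C=C(C1=CC(=O)[C@@](C)(CC=O)O1)[C@H](O[Si](C)(C)C(C)(C)C)[C@H](OC(=O)C(C)=C)/C=C(\CB1OC(C)(C)C(C)(C)O1)C(=O)OC
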